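**Conventions and assumptions**

- Rings A1, A2 and A3 are the three resorcinol-derived rings counted from the stilbene end; ring D is the terminal 3,5-dioxygenated phenyl ring. Dihydrobenzofurans 1, 2 and 3 are fused to rings A1, A2 and A3 and are numbered O1, C2, C3, C3a, C4–C7, C7a.
- G1 = (2R,3R)-6-methoxy-2-(4-methoxyphenyl)-4-[(E)-2-(4-methoxyphenyl)ethenyl]-2,3-dihydro-1-benzofuran-3-yl.
- G2 = (2S,3S)-6-methoxy-2-(4-methoxyphenyl)-4-(G1)-2,3-dihydro-1-benzofuran-3-yl.
- Assumption: with Pd(OCOCF3)2 the ligand (S)-t-BuPyOx, (S)-4-tert-butyl-2-(pyridin-2-yl)-4,5-dihydrooxazole, is taken to give the (2R)-flavanone; if the sense is the opposite, the two ligand enantiomers change places in steps 4, 10 and 15.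
- Compounds 1, 2, 5, 8, 15 and 17 are taken as commercial.

## Analysis of the target

Miyabenol A is a resveratrol tetramer in which three 2-(4-hydroxyphenyl)-3-aryl-2,3-dihydrobenzofurans are joined head to tail. C3 of dihydrobenzofuran 1 carries ring A2, C3 of dihydrobenzofuran 2 carries ring A3, C3 of dihydrobenzofuran 3 carries ring D, and C4 of ring A1 bears the (E)-4-hydroxystyryl group. The six stereocentres are trans within each five-membered ring and read (2R,3R), (2S,3S), (2R,3R) along the chain, so the middle unit is the mirror image of its neighbours and no relay of configuration from unit to unit can be used. Every C3 is a diarylmethine flanked by the C2 aryl group and by the substituent on C4 of its own ring, which makes the C3–aryl bonds the most congested in the molecule. The sensitive groups are the nine phenols, the electron-rich stilbene (light, acid, electrophilic oxidants) and the benzylic C2–O bonds, which ionise under Lewis acids; in flavanone-type intermediates the same C2–O bond is β to a ketone and can open by retro-oxa-Michael reaction. The difficulty is to build one motif three times with alternating absolute sense and rising steric load. The strategy rests on the fact that in each dihydrobenzofuran O1, C2 with its aryl group, C3 and the fused ring are those of a 2-arylchroman-4-one lacking C4. Moving C4a from C4 to C3 contracts the flavanone ring and pushes C4 out as a carboxyl group, which is then exchanged for the next aryl ring.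

## Retrosynthetic reasoning

36 back to 35. Only the nine O–methyl bonds are cut. Methyl ethers are kept throughout because they survive Friedel–Crafts acylation, lithium amide, organozinc–nickel chemistry and light. The forward step has to cleave all nine without ionising the C2–O bonds.

35 back to 34 and 1. The bond between C3 of dihydrobenzofuran 3 and ring D is cut. It is cut here because it can be made through a planar benzylic radical at C3, which the aryl group approaches anti to the C2 aryl group, so the trans relation arises with the bond. Ring D comes from metalated 1, and 34 is the activated ester of acid 33 with 17.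

33 back to 30 (key disconnection). The C3–C3a bond is cut and C3a is reconnected to the carboxyl carbon, which re-expands the five-membered ring to the 3-diazochroman-4-one 30. This turns C2 into a flavanone stereocentre that a catalyst can set, and the carboxyl group needed for the arylation is a by-product of the contraction. Forward, C4a must shift from C4 to C3 as the diazo group leaves, ketene 31 must be trapped as ester 32, and C2 and the remote stilbene must stay untouched.

30 back to 28, then 27 and 8. The diazo group goes back to the methylene group of flavanone 28. The C2–aryl bond is then cut to give the flat chromone 27 and boronic acid 8, so that a chiral catalyst sets C2 on an achiral ring carbon, independent of the resident stereocentres.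

27 back to 26 and 7. The bond from C3 of dihydrobenzofuran 2 to ring A3 is cut, again as a radical arylation. The aryl partner is metalated 7, a complete chromone, so no phenol or acetyl manipulation is needed on advanced material.

26 back to 25, 22, 20, then 19 and 8; 19 back to 18 and 7. These are the same four operations one unit earlier. The mirror-image middle unit only needs the other hand of the catalyst in the conjugate addition.

18 back to 16, then 14 and 15. The aryl–vinyl bond of the stilbene is cut at C4 of ring A1. The stilbene is introduced only after the first ring contraction; otherwise the styryl group would be conjugated with the chromanone carbonyl during irradiation and exposed to divalent palladium.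

14 back to 11, 9, then 7 and 8. This is the first cycle, run on the bromide.

7 back to 4 and 5, then 3, then 1 and 2. C2 of the chromone comes from 5 and C3 from the acetyl methyl group of 2. The single building block 7 serves as ring A1, ring A2 and ring A3.

## Alternatives that were turned down

Alternative 1: The O1–C2 bond of dihydrobenzofuran 2 is cut. The precursor would be a ring-opened diaryl-dihydrocoumarin carrying a redox-active ester on the future C2 and a silylated ring A2 oxygen. In the forward step a photoredox catalyst would reduce the ester; decarboxylation, oxidation of the benzylic radical to the cation and capture by the ring A2 oxygen would close the middle ring and give A1, which carries bromine on ring A1 for later attachment of the styryl group.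
- For: it is convergent, the C2–O closure should end trans under both kinetic and thermodynamic control, and the stilbene is absent during the photochemical step. On that last point it is stronger than the chosen route, which relies on wavelength selection, and its longest linear sequence would be shorter.
- Against: it makes only the middle ring. The diarylmethine centre of unit 2, which must be opposite in sense to both neighbours, has to be set against two remote units with no evident controlling element. The free cation at C2 sits among several electron-rich rings, so Friedel–Crafts capture or loss of the C3 proton competes with attack by a poorly nucleophilic silylated oxygen. A late coupling at the most hindered position of A1 adds steps.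
- In its place the chosen route offers one catalyst-controlled cycle for all three rings, no cation at C2, and alternation of configuration by a change of ligand hand.

Alternative 2: Ring A2 is disconnected across two of its ring bonds. An alkynyl ketone joining C3 of dihydrobenzofuran 1 to ring A3 would undergo a Diels–Alder reaction with an electron-rich bis-silyloxy alkoxy diene, and elimination would aromatise the adduct to the 2,4-dihydroxybenzophenone A2.
- For: it is highly convergent, and ring A2 is grown around the congested C3 instead of being coupled to it. Here it is stronger than the chosen route, whose steps 9 and 14 force an ortho-substituted aryl group onto a flanked radical. The regiochemistry follows from the polarisation of the ynone, and the two phenols come out differentiated.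
- Against: A2 contains neither stereocentre of dihydrobenzofuran 2, so the carbonyl carbon must still be turned into C3 and a C2 aryl carbon added with (2S,3S) configuration against both neighbours. In the ynone the C3–H of dihydrobenzofuran 1 is propargylic and vinylogously acidic, so allenyl enolate formation threatens epimerisation or β-elimination of the ring oxygen. The cycloaddition to so hindered an ynone would be slow, and four or five further operations would follow.
- The chosen route sets each centre as the ring is made.

Alternative 3: The C2–C3 bond of dihydrobenzofuran 2 is cut. A diaryldiazomethane between rings A2 and A3 would give, with a chiral dirhodium tetracarboxylate, a donor–donor carbene that inserts into the benzylic C–H bond of an ortho 4-methoxybenzyl ether and delivers A3, which is identical with 35.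
- For: it is the most convergent plan, sets both centres in one catalytic step, and leaves only the deprotection. In end-game brevity it is stronger than the chosen route, which needs three steps after its key step.
- Against: insertions of this kind tend to give the cis-2,3-diaryl ring, while trans is required and a diarylmethine C3 cannot be equilibrated by base. The diazo carbon lies between a di-ortho-substituted and an ortho-substituted ring, so preparing it from the hindered ketone is doubtful. The free carbene has other outlets: the C2–H and C3–H bonds of units 1 and 3, the stilbene and the methoxyarenes. The catalyst would also have to override four resident stereocentres.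
- The chosen route passes through no free carbene and decides trans separately by anti addition to a planar radical.

Key step: step 17

## Route

Step 1
Reactants: 1 1-bromo-3,5-dimethoxybenzene; 2 acetyl chloride
Product: 3 1-(2-bromo-4,6-dimethoxyphenyl)ethan-1-one
Conditions: AlCl3, CH2Cl2, 0 °C
Reagents that add atoms: none
Why: Friedel–Crafts acylation; attack should occur at C2 of 1, para to one methoxy group and ortho to the other, rather than at C4 between the two methoxy groups. This places the acetyl group next to the bromide, as the chromone needs.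

Step 2
Reactants: 3 1-(2-bromo-4,6-dimethoxyphenyl)ethan-1-one
Product: 4 1-(2-bromo-6-hydroxy-4-methoxyphenyl)ethan-1-one
Conditions: BCl3, CH2Cl2, −78 → 0 °C
Reagents that add atoms: none
Why: Chelation-controlled ether cleavage; boron bound to the ketone oxygen cleaves only the ortho methyl ether through a six-membered chelate. The para methoxy group and the bromide are left.

Step 3
Reactants: 4 1-(2-bromo-6-hydroxy-4-methoxyphenyl)ethan-1-one; 5 N,N-dimethylformamide dimethyl acetal
Product: 7 5-bromo-7-methoxy-4H-chromen-4-one, via enaminone 6 (not isolated)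
Conditions: 5, toluene, 90 °C; then conc. HCl, CH2Cl2, 40 °C
Reagents that add atoms: none
Why: Condensation of the acetyl methyl group with the amide acetal gives the enaminone; acid then promotes addition of the phenol to the β-carbon and loss of dimethylamine. This is the standard enaminone route to chromones.

Step 4
Reactants: 7 5-bromo-7-methoxy-4H-chromen-4-one; 8 4-methoxyphenylboronic acid
Product: 9 (2R)-5-bromo-7-methoxy-2-(4-methoxyphenyl)-2,3-dihydro-4H-chromen-4-one
Conditions: Pd(OCOCF3)2 (5 mol%), (S)-t-BuPyOx (6 mol%), NH4PF6 (30 mol%), H2O (5 equiv), ClCH2CH2Cl, 60 °C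
Reagents that add atoms: none
Why: Palladium-catalysed enantioselective conjugate addition of an arylboronic acid to a chromone: the aryl–palladium species adds across C2=C3 and the palladium enolate is protonated. The tert-butyl group of the ligand differentiates the two faces of the flat chromone and sets C2 as (R). The C–Br bond should be inert to the cationic divalent palladium catalyst.

Step 5
Reactants: 9 (2R)-5-bromo-7-methoxy-2-(4-methoxyphenyl)-2,3-dihydro-4H-chromen-4-one
Product: 11 (2S)-5-bromo-3-diazo-7-methoxy-2-(4-methoxyphenyl)-2,3-dihydro-4H-chromen-4-one, via trifluoroacetyl ketone 10 (not isolated)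
Conditions: LiN(SiMe3)2, THF, −78 °C; CF3CO2CH2CF3; then MsN3, Et3N, H2O, MeCN, 0 °C
Reagents that add atoms: 2,2,2-trifluoroethyl trifluoroacetate, O=C(OCC(F)(F)F)C(F)(F)F (its acyl group stays only in 10); methanesulfonyl azide, CS(=O)(=O)N=[N+]=[N-]
Why: Detrifluoroacetylative diazo transfer: the kinetic lithium enolate is acylated at −78 °C, and the activated β-diketone takes the diazo group from the sulfonyl azide with loss of the trifluoroacetyl group. Low temperature and a short enolate lifetime are meant to suppress β-elimination of the ring oxygen, which would open the ring and erode C2. C2 keeps its arrangement; the descriptor changes to (S) only because the diazo carbon now outranks the aryl group.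

Step 6
Reactants: 11 (2S)-5-bromo-3-diazo-7-methoxy-2-(4-methoxyphenyl)-2,3-dihydro-4H-chromen-4-one
Product: 14 (2R,3R)-4-bromo-6-methoxy-2-(4-methoxyphenyl)-2,3-dihydro-1-benzofuran-3-carboxylic acid, via ketene 12 (not isolated), via methyl ester 13 (not isolated)
Conditions: hν (440 nm LED), THF/MeOH, 20 °C; NaOMe (0.3 equiv), 40 °C; then LiOH, H2O, 50 °C; HCl work-up
Reagents that add atoms: methanol, CO (its methoxy group stays only in 13); lithium hydroxide, [Li+].[OH-] (its oxygen ends in the carboxyl group)
Why: Photochemical Wolff ring contraction: as dinitrogen leaves, C4a migrates from the carbonyl carbon to the diazo carbon and methanol traps ketene 12. C-protonation of the ester enol from the face away from the C2 aryl group would leave the ester cis, so NaOMe equilibrates C3 to the trans ester 13 (thermodynamic control) before LiOH hydrolyses it. C2 is not involved, and the step rehearses the key step on a simple substrate without a stilbene.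

Step 7
Reactants: 14 (2R,3R)-4-bromo-6-methoxy-2-(4-methoxyphenyl)-2,3-dihydro-1-benzofuran-3-carboxylic acid; 15 (E)-2-(4-methoxyphenyl)ethenylboronic acid
Product: 16 (2R,3R)-6-methoxy-2-(4-methoxyphenyl)-4-[(E)-2-(4-methoxyphenyl)ethenyl]-2,3-dihydro-1-benzofuran-3-carboxylic acid
Conditions: Pd(OAc)2 (5 mol%), SPhos (10 mol%), K3PO4, toluene/H2O, 80 °C
Reagents that add atoms: none
Why: Suzuki–Miyaura coupling with retention of the E geometry of the alkenylboronic acid; the biarylphosphine copes with the ortho-substituted bromide and the carboxylate is tolerated. From here on the stilbene is insulated from every later diazo ketone by an sp3 carbon.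

Step 8
Reactants: 16 (2R,3R)-6-methoxy-2-(4-methoxyphenyl)-4-[(E)-2-(4-methoxyphenyl)ethenyl]-2,3-dihydro-1-benzofuran-3-carboxylic acid; 17 N-hydroxyphthalimide
Product: 18 1,3-dioxoisoindolin-2-yl (2R,3R)-6-methoxy-2-(4-methoxyphenyl)-4-[(E)-2-(4-methoxyphenyl)ethenyl]-2,3-dihydro-1-benzofuran-3-carboxylate
Conditions: DIC, DMAP (10 mol%), CH2Cl2, 20 °C
Reagents that add atoms: none
Why: Carbodiimide (Steglich-type) esterification gives the redox-active ester; the C3 configuration is of no consequence, since the next step passes through a planar radical.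

Step 9
Reactants: 18 1,3-dioxoisoindolin-2-yl ester of 16; 7 5-bromo-7-methoxy-4H-chromen-4-one (as its zinc reagent)
Product: 19 7-methoxy-5-(G1)-4H-chromen-4-one
Conditions: 7 (3 equiv), Zn, LiCl, THF, 40 °C; then 18, NiCl2·glyme (20 mol%), 4,4′-di-tert-butyl-2,2′-bipyridine (40 mol%), THF/DMF, 25 °C
Reagents that add atoms: none
Why: LiCl-mediated insertion of zinc into the C–Br bond next to the carbonyl group gives the arylzinc bromide; nickel-catalysed decarboxylative Negishi-type arylation of the redox-active ester follows. Electron transfer from low-valent nickel fragments 18 to the planar benzylic C3 radical, which the aryl–nickel species captures on the face away from the C2 aryl group; reductive elimination from trivalent nickel gives the 2,3-trans product with C3 (R). The chromone enters whole, so 19 is at once the substrate of the next conjugate addition.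

Step 10
Reactants: 19 7-methoxy-5-(G1)-4H-chromen-4-one; 8 4-methoxyphenylboronic acid
Product: 20 (2S)-7-methoxy-2-(4-methoxyphenyl)-5-(G1)-2,3-dihydro-4H-chromen-4-one
Conditions: Pd(OCOCF3)2 (5 mol%), (R)-t-BuPyOx (6 mol%), NH4PF6 (30 mol%), H2O (5 equiv), ClCH2CH2Cl, 60 °C
Reagents that add atoms: none
Why: The same conjugate addition as in step 4 with the enantiomeric ligand, which sets C2 of the middle unit as (S). The resident stereocentres sit on the C5 substituent, remote from C2, so catalyst control should prevail; the isolated stilbene is a poor partner for the aryl–palladium species.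

Step 11
Reactants: 20 (2S)-7-methoxy-2-(4-methoxyphenyl)-5-(G1)-2,3-dihydro-4H-chromen-4-one
Product: 22 (2R)-3-diazo-7-methoxy-2-(4-methoxyphenyl)-5-(G1)-2,3-dihydro-4H-chromen-4-one, via trifluoroacetyl ketone 21 (not isolated)
Conditions: LiN(SiMe3)2, THF, −78 °C; CF3CO2CH2CF3; then MsN3, Et3N, H2O, MeCN, 0 °C
Reagents that add atoms: 2,2,2-trifluoroethyl trifluoroacetate, O=C(OCC(F)(F)F)C(F)(F)F (its acyl group stays only in 21); methanesulfonyl azide, CS(=O)(=O)N=[N+]=[N-]
Why: Detrifluoroacetylative diazo transfer as in step 5; the α-methylene group is by far the most acidic site, the diarylmethine and benzylic ether protons of unit 1 being untouched by the amide base at −78 °C. C2 keeps its arrangement (the descriptor becomes (R) for the reason given in step 5).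

Step 12
Reactants: 22 (2R)-3-diazo-7-methoxy-2-(4-methoxyphenyl)-5-(G1)-2,3-dihydro-4H-chromen-4-one
Product: 25 (2S,3S)-6-methoxy-2-(4-methoxyphenyl)-4-(G1)-2,3-dihydro-1-benzofuran-3-carboxylic acid, via ketene 23 (not isolated), via methyl ester 24 (not isolated)
Conditions: hν (440 nm LED), THF/MeOH, 20 °C; NaOMe (0.3 equiv), 40 °C; then LiOH, H2O, 50 °C; HCl work-up
Reagents that add atoms: methanol, CO (its methoxy group stays only in 24); lithium hydroxide, [Li+].[OH-] (its oxygen ends in the carboxyl group)
Why: Photochemical Wolff ring contraction as in step 6, followed by methoxide equilibration of C3 to the trans ester and hydrolysis. Visible light is absorbed only by the diazo ketone; the stilbene, now not conjugated with it, is expected to absorb only in the ultraviolet and to keep its E geometry.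

Step 13
Reactants: 25 (2S,3S)-6-methoxy-2-(4-methoxyphenyl)-4-(G1)-2,3-dihydro-1-benzofuran-3-carboxylic acid; 17 N-hydroxyphthalimide
Product: 26 1,3-dioxoisoindolin-2-yl (2S,3S)-6-methoxy-2-(4-methoxyphenyl)-4-(G1)-2,3-dihydro-1-benzofuran-3-carboxylate
Conditions: DIC, DMAP (10 mol%), CH2Cl2, 20 °C
Reagents that add atoms: none
Why: Carbodiimide esterification to the redox-active ester, as in step 8.

Step 14
Reactants: 26 1,3-dioxoisoindolin-2-yl ester of 25; 7 5-bromo-7-methoxy-4H-chromen-4-one (as its zinc reagent)
Product: 27 7-methoxy-5-(G2)-4H-chromen-4-one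
Conditions: 7 (3 equiv), Zn, LiCl, THF, 40 °C; then 26, NiCl2·glyme (20 mol%), 4,4′-di-tert-butyl-2,2′-bipyridine (40 mol%), THF/DMF, 25 °C
Reagents that add atoms: none
Why: Nickel-catalysed decarboxylative Negishi-type arylation as in step 9; the planar C3 radical of dihydrobenzofuran 2 is arylated anti to its C2 aryl group, giving trans with C3 (S). Ring A3 arrives as a complete chromone.

Step 15
Reactants: 27 7-methoxy-5-(G2)-4H-chromen-4-one; 8 4-methoxyphenylboronic acid
Product: 28 (2R)-7-methoxy-2-(4-methoxyphenyl)-5-(G2)-2,3-dihydro-4H-chromen-4-one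
Conditions: Pd(OCOCF3)2 (5 mol%), (S)-t-BuPyOx (6 mol%), NH4PF6 (30 mol%), H2O (5 equiv), ClCH2CH2Cl, 60 °C
Reagents that add atoms: none
Why: Palladium-catalysed enantioselective conjugate addition as in step 4; the (S)-ligand sets C2 of the last unit as (R) under catalyst control.

Step 16
Reactants: 28 (2R)-7-methoxy-2-(4-methoxyphenyl)-5-(G2)-2,3-dihydro-4H-chromen-4-one
Product: 30 (2S)-3-diazo-7-methoxy-2-(4-methoxyphenyl)-5-(G2)-2,3-dihydro-4H-chromen-4-one, via trifluoroacetyl ketone 29 (not isolated)
Conditions: LiN(SiMe3)2, THF, −78 °C; CF3CO2CH2CF3; then MsN3, Et3N, H2O, MeCN, 0 °C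
Reagents that add atoms: 2,2,2-trifluoroethyl trifluoroacetate, O=C(OCC(F)(F)F)C(F)(F)F (its acyl group stays only in 29); methanesulfonyl azide, CS(=O)(=O)N=[N+]=[N-]
Why: Detrifluoroacetylative diazo transfer as in steps 5 and 11, run cold so that the enolates do not open the pyranone ring by retro-oxa-Michael reaction. C2 keeps its arrangement; the descriptor becomes (S) by the change of priorities only.

Step 17
Reactants: 30 (2S)-3-diazo-7-methoxy-2-(4-methoxyphenyl)-5-(G2)-2,3-dihydro-4H-chromen-4-one
Product: 33 (2R,3R)-6-methoxy-2-(4-methoxyphenyl)-4-(G2)-2,3-dihydro-1-benzofuran-3-carboxylic acid, via ketene 31 (not isolated), via methyl ester 32 (not isolated)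
Conditions: hν (440 nm LED), THF/MeOH, 20 °C; NaOMe (0.3 equiv), 40 °C; then LiOH, H2O, 50 °C; HCl work-up
Reagents that add atoms: methanol, CO (its methoxy group stays only in 32); lithium hydroxide, [Li+].[OH-] (its oxygen ends in the carboxyl group)
Why: Light of 440 nm excites only the diazo ketone, whose diazo and carbonyl groups are held syn-periplanar by the ring, so loss of dinitrogen and the 1,2-shift of C4a of ring A3 from the carbonyl carbon to the diazo carbon occur in one event and give ketene 31 with the new C3–C3a bond; this is the photochemical Wolff rearrangement, the established ring contraction of cyclic α-diazo ketones including 3-diazochroman-4-ones. The five-membered ring is therefore not closed by a cyclisation but arises by contraction of the six-membered ring, the former C4 being pushed out as the exocyclic ketene carbon. Methanol adds to 31 and the ester enol is protonated on carbon mainly from the face away from the C2 aryl group, which by itself would leave the ester cis to that group; NaOMe then equilibrates C3 through the ester enolate to the trans ester 32, and LiOH hydrolyses it to 33. C3 is thus set under thermodynamic control, which is why the ketene is trapped with methanol and not with water: a carboxylate could not be equilibrated by mild base. C2 takes no part and keeps the configuration set in step 15; opening of the ester enolate is disfavoured because the C2–O bond lies in the nodal plane of the enolate. The selectivity needed is migration of the ring carbon over a 1,2-hydride or 1,2-aryl shift from C2 and over carbene insertions, and it is secured by the concerted pathway of the locked s-cis diazo ketone under direct irradiation without a metal. The isolated stilbene is expected to absorb only in the ultraviolet and should keep its E geometry. Because step 19 passes through a planar radical at C3, incomplete equilibration here would cost nothing in the final product.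

Step 18
Reactants: 33 (2R,3R)-6-methoxy-2-(4-methoxyphenyl)-4-(G2)-2,3-dihydro-1-benzofuran-3-carboxylic acid; 17 N-hydroxyphthalimide
Product: 34 1,3-dioxoisoindolin-2-yl (2R,3R)-6-methoxy-2-(4-methoxyphenyl)-4-(G2)-2,3-dihydro-1-benzofuran-3-carboxylate
Conditions: DIC, DMAP (10 mol%), CH2Cl2, 20 °C
Reagents that add atoms: none
Why: Carbodiimide esterification to the redox-active ester, as in steps 8 and 13.

Step 19
Reactants: 34 1,3-dioxoisoindolin-2-yl ester of 33; 1 1-bromo-3,5-dimethoxybenzene (as its zinc reagent)
Product: 35 (2R,3R)-3-(3,5-dimethoxyphenyl)-6-methoxy-2-(4-methoxyphenyl)-4-(G2)-2,3-dihydro-1-benzofuran (nona-O-methylmiyabenol A)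
Conditions: 1, Mg, LiCl, THF; ZnCl2; then 34, NiCl2·glyme (20 mol%), 4,4′-di-tert-butyl-2,2′-bipyridine (40 mol%), THF/DMF, 25 °C
Reagents that add atoms: none
Why: Nickel-catalysed decarboxylative Negishi-type arylation with 3,5-dimethoxyphenylzinc chloride; the planar C3 radical of dihydrobenzofuran 3 is arylated anti to the C2 aryl group, which sets the last stereocentre trans with C3 (R). This arylzinc has no ortho substituent, so the coupling is the least hindered of the three.

Step 20
Reactants: 35 nona-O-methylmiyabenol A
Product: 36 miyabenol A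
Conditions: BBr3, CH2Cl2, −78 → 20 °C; then MeOH, H2O
Reagents that add atoms: none
Why: Lewis-acid cleavage of the nine aryl methyl ethers by bromide attack on the boron-activated methyl groups. Low temperature and excess reagent are meant to outrun ionisation of the benzylic C2–O bonds.

## Compound list

1 | 1-bromo-3,5-dimethoxybenzene | COc1cc(Br)cc(OC)c1 | starting material
2 | acetyl chloride | CC(=O)Cl | starting material
3 | 1-(2-bromo-4,6-dimethoxyphenyl)ethan-1-one | CC(=O)c1c(Br)cc(OC)cc1OC | intermediate
4 | 1-(2-bromo-6-hydroxy-4-methoxyphenyl)ethan-1-one | CC(=O)c1c(Br)cc(OC)cc1O | intermediate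
5 | N,N-dimethylformamide dimethyl acetal | COC(OC)N(C)C | starting material
6 | (E)-1-(2-bromo-6-hydroxy-4-methoxyphenyl)-3-(dimethylamino)prop-2-en-1-one | CN(C)/C=C/C(=O)c1c(Br)cc(OC)cc1O | intermediate
7 | 5-bromo-7-methoxy-4H-chromen-4-one | COc1cc(Br)c2c(c1)OC=CC2=O | intermediate
8 | 4-methoxyphenylboronic acid | COc1ccc(B(O)O)cc1 | starting material
9 | (2R)-5-bromo-7-methoxy-2-(4-methoxyphenyl)-2,3-dihydro-4H-chromen-4-one | Brc1cc(OC)cc2c1C(=O)C[C@H](c1ccc(OC)cc1)O2 | intermediate
10 | 3-trifluoroacetyl derivative of 9 (enolised β-diketone, C2 as in 9) | Brc1cc(OC)cc2c1C(O)=C(C(=O)C(F)(F)F)[C@H](c1ccc(OC)cc1)O2 | intermediate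
11 | (2S)-5-bromo-3-diazo-7-methoxy-2-(4-methoxyphenyl)-2,3-dihydro-4H-chromen-4-one (C2 arranged as in 9) | Brc1cc(OC)cc2c1C(=O)C(=[N+]=[N-])[C@H](c1ccc(OC)cc1)O2 | intermediate
12 | 4-bromo-6-methoxy-2-(4-methoxyphenyl)-3-(oxomethylidene)-2,3-dihydro-1-benzofuran (ketene, C2 as in 11) | Brc1cc(OC)cc2c1C(=C=O)[C@H](c1ccc(OC)cc1)O2 | intermediate
13 | methyl (2R,3R)-4-bromo-6-methoxy-2-(4-methoxyphenyl)-2,3-dihydro-1-benzofuran-3-carboxylate | Brc1cc(OC)cc2c1[C@@H](C(=O)OC)[C@H](c1ccc(OC)cc1)O2 | intermediate
14 | (2R,3R)-4-bromo-6-methoxy-2-(4-methoxyphenyl)-2,3-dihydro-1-benzofuran-3-carboxylic acid | Brc1cc(OC)cc2c1[C@@H](C(=O)O)[C@H](c1ccc(OC)cc1)O2 | intermediate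
15 | (E)-2-(4-methoxyphenyl)ethenylboronic acid | COc1ccc(/C=C/B(O)O)cc1 | starting material
16 | (2R,3R)-6-methoxy-2-(4-methoxyphenyl)-4-[(E)-2-(4-methoxyphenyl)ethenyl]-2,3-dihydro-1-benzofuran-3-carboxylic acid | COc1ccc(/C=C/c2cc(OC)cc3c2[C@@H](C(=O)O)[C@H](c2ccc(OC)cc2)O3)cc1 | intermediate
17 | N-hydroxyphthalimide | O=C1c2ccccc2C(=O)N1O | starting material
18 | 1,3-dioxoisoindolin-2-yl (2R,3R)-6-methoxy-2-(4-methoxyphenyl)-4-[(E)-2-(4-methoxyphenyl)ethenyl]-2,3-dihydro-1-benzofuran-3-carboxylate | COc1ccc(/C=C/c2cc(OC)cc3c2[C@@H](C(=O)ON2C(=O)c4ccccc4C2=O)[C@H](c2ccc(OC)cc2)O3)cc1 | intermediate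
19 | 7-methoxy-5-(G1)-4H-chromen-4-one | COc1ccc(/C=C/c2cc(OC)cc3c2[C@@H](c2cc(OC)cc4c2C(=O)C=CO4)[C@H](c2ccc(OC)cc2)O3)cc1 | intermediate
20 | (2S)-7-methoxy-2-(4-methoxyphenyl)-5-(G1)-2,3-dihydro-4H-chromen-4-one | COc1ccc(/C=C/c2cc(OC)cc3c2[C@@H](c2cc(OC)cc4c2C(=O)C[C@@H](c2ccc(OC)cc2)O4)[C@H](c2ccc(OC)cc2)O3)cc1 | intermediate
21 | 3-trifluoroacetyl derivative of 20 (enolised β-diketone, C2 as in 20) | COc1ccc(/C=C/c2cc(OC)cc3c2[C@@H](c2cc(OC)cc4c2C(O)=C(C(=O)C(F)(F)F)[C@@H](c2ccc(OC)cc2)O4)[C@H](c2ccc(OC)cc2)O3)cc1 | intermediate
22 | (2R)-3-diazo-7-methoxy-2-(4-methoxyphenyl)-5-(G1)-2,3-dihydro-4H-chromen-4-one (C2 arranged as in 20) | COc1ccc(/C=C/c2cc(OC)cc3c2[C@@H](c2cc(OC)cc4c2C(=O)C(=[N+]=[N-])[C@@H](c2ccc(OC)cc2)O4)[C@H](c2ccc(OC)cc2)O3)cc1 | intermediate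
23 | 6-methoxy-2-(4-methoxyphenyl)-3-(oxomethylidene)-4-(G1)-2,3-dihydro-1-benzofuran (ketene, C2 as in 22) | COc1ccc(/C=C/c2cc(OC)cc3c2[C@@H](c2cc(OC)cc4c2C(=C=O)[C@@H](c2ccc(OC)cc2)O4)[C@H](c2ccc(OC)cc2)O3)cc1 | intermediate
24 | methyl (2S,3S)-6-methoxy-2-(4-methoxyphenyl)-4-(G1)-2,3-dihydro-1-benzofuran-3-carboxylate | COc1ccc(/C=C/c2cc(OC)cc3c2[C@@H](c2cc(OC)cc4c2[C@H](C(=O)OC)[C@@H](c2ccc(OC)cc2)O4)[C@H](c2ccc(OC)cc2)O3)cc1 | intermediate
25 | (2S,3S)-6-methoxy-2-(4-methoxyphenyl)-4-(G1)-2,3-dihydro-1-benzofuran-3-carboxylic acid | COc1ccc(/C=C/c2cc(OC)cc3c2[C@@H](c2cc(OC)cc4c2[C@H](C(=O)O)[C@@H](c2ccc(OC)cc2)O4)[C@H](c2ccc(OC)cc2)O3)cc1 | intermediate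
26 | 1,3-dioxoisoindolin-2-yl (2S,3S)-6-methoxy-2-(4-methoxyphenyl)-4-(G1)-2,3-dihydro-1-benzofuran-3-carboxylate | COc1ccc(/C=C/c2cc(OC)cc3c2[C@@H](c2cc(OC)cc4c2[C@H](C(=O)ON2C(=O)c5ccccc5C2=O)[C@@H](c2ccc(OC)cc2)O4)[C@H](c2ccc(OC)cc2)O3)cc1 | intermediate
27 | 7-methoxy-5-(G2)-4H-chromen-4-one | COc1ccc(/C=C/c2cc(OC)cc3c2[C@@H](c2cc(OC)cc4c2[C@H](c2cc(OC)cc5c2C(=O)C=CO5)[C@@H](c2ccc(OC)cc2)O4)[C@H](c2ccc(OC)cc2)O3)cc1 | intermediate
28 | (2R)-7-methoxy-2-(4-methoxyphenyl)-5-(G2)-2,3-dihydro-4H-chromen-4-one | COc1ccc(/C=C/c2cc(OC)cc3c2[C@@H](c2cc(OC)cc4c2[C@H](c2cc(OC)cc5c2C(=O)C[C@H](c2ccc(OC)cc2)O5)[C@@H](c2ccc(OC)cc2)O4)[C@H](c2ccc(OC)cc2)O3)cc1 | intermediate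
29 | 3-trifluoroacetyl derivative of 28 (enolised β-diketone, C2 as in 28) | COc1ccc(/C=C/c2cc(OC)cc3c2[C@@H](c2cc(OC)cc4c2[C@H](c2cc(OC)cc5c2C(O)=C(C(=O)C(F)(F)F)[C@H](c2ccc(OC)cc2)O5)[C@@H](c2ccc(OC)cc2)O4)[C@H](c2ccc(OC)cc2)O3)cc1 | intermediate
30 | (2S)-3-diazo-7-methoxy-2-(4-methoxyphenyl)-5-(G2)-2,3-dihydro-4H-chromen-4-one (C2 arranged as in 28) | COc1ccc(/C=C/c2cc(OC)cc3c2[C@@H](c2cc(OC)cc4c2[C@H](c2cc(OC)cc5c2C(=O)C(=[N+]=[N-])[C@H](c2ccc(OC)cc2)O5)[C@@H](c2ccc(OC)cc2)O4)[C@H](c2ccc(OC)cc2)O3)cc1 | intermediate
31 | 6-methoxy-2-(4-methoxyphenyl)-3-(oxomethylidene)-4-(G2)-2,3-dihydro-1-benzofuran (ketene, C2 as in 30) | COc1ccc(/C=C/c2cc(OC)cc3c2[C@@H](c2cc(OC)cc4c2[C@H](c2cc(OC)cc5c2C(=C=O)[C@H](c2ccc(OC)cc2)O5)[C@@H](c2ccc(OC)cc2)O4)[C@H](c2ccc(OC)cc2)O3)cc1 | intermediate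
32 | methyl (2R,3R)-6-methoxy-2-(4-methoxyphenyl)-4-(G2)-2,3-dihydro-1-benzofuran-3-carboxylate | COc1ccc(/C=C/c2cc(OC)cc3c2[C@@H](c2cc(OC)cc4c2[C@H](c2cc(OC)cc5c2[C@@H](C(=O)OC)[C@H](c2ccc(OC)cc2)O5)[C@@H](c2ccc(OC)cc2)O4)[C@H](c2ccc(OC)cc2)O3)cc1 | intermediate
33 | (2R,3R)-6-methoxy-2-(4-methoxyphenyl)-4-(G2)-2,3-dihydro-1-benzofuran-3-carboxylic acid | COc1ccc(/C=C/c2cc(OC)cc3c2[C@@H](c2cc(OC)cc4c2[C@H](c2cc(OC)cc5c2[C@@H](C(=O)O)[C@H](c2ccc(OC)cc2)O5)[C@@H](c2ccc(OC)cc2)O4)[C@H](c2ccc(OC)cc2)O3)cc1 | intermediate
34 | 1,3-dioxoisoindolin-2-yl (2R,3R)-6-methoxy-2-(4-methoxyphenyl)-4-(G2)-2,3-dihydro-1-benzofuran-3-carboxylate | COc1ccc(/C=C/c2cc(OC)cc3c2[C@@H](c2cc(OC)cc4c2[C@H](c2cc(OC)cc5c2[C@@H](C(=O)ON2C(=O)c6ccccc6C2=O)[C@H](c2ccc(OC)cc2)O5)[C@@H](c2ccc(OC)cc2)O4)[C@H](c2ccc(OC)cc2)O3)cc1 | intermediate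
35 | nona-O-methylmiyabenol A, (2R,3R)-3-(3,5-dimethoxyphenyl)-6-methoxy-2-(4-methoxyphenyl)-4-(G2)-2,3-dihydro-1-benzofuran | COc1ccc(/C=C/c2cc(OC)cc3c2[C@@H](c2cc(OC)cc4c2[C@H](c2cc(OC)cc5c2[C@@H](c2cc(OC)cc(OC)c2)[C@H](c2ccc(OC)cc2)O5)[C@@H](c2ccc(OC)cc2)O4)[C@H](c2ccc(OC)cc2)O3)cc1 | intermediate
36 | miyabenol A; dihydrobenzofuran 1 (2R,3R), dihydrobenzofuran 2 (2S,3S), dihydrobenzofuran 3 (2R,3R), E-stilbene | Oc1ccc(/C=C/c2cc(O)cc3c2[C@@H](c2cc(O)cc4c2[C@H](c2cc(O)cc5c2[C@@H](c2cc(O)cc(O)c2)[C@H](c2ccc(O)cc2)O5)[C@@H](c2ccc(O)cc2)O4)[C@H](c2ccc(O)cc2)O3)cc1 | target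

## Step count and least certain steps

Total step count: 20. Longest linear sequence: 20 steps (1 to 36); building block 7 is used three times (steps 4, 9 and 14).

Step 17 (key step).
- What may go wrong: the excited diazo ketone may leave the concerted pathway, because the bulky C5 substituent can twist the carbonyl group out of the ideal geometry. Carbene chemistry would then follow: a 1,2-hydride shift from C2 with aromatisation of the pyranone ring, or insertion into the O–H bond of the alcohol. Less likely is sensitised E/Z isomerisation of the stilbene by energy transfer.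
- Fallback: it sets out from 26 and gives up both light and the flavanone. 26 is coupled under the conditions of step 14 with the zinc reagent (Zn, LiCl) of the separately prepared methyl 2-[2-iodo-4-methoxy-6-[(4-methoxyphenyl)methoxy]phenyl]acetate F1, to give methyl 2-[2-(G2)-4-methoxy-6-[(4-methoxyphenyl)methoxy]phenyl]acetate F2. Diazo transfer with 4-acetamidobenzenesulfonyl azide and DBU gives methyl 2-diazo-2-[2-(G2)-4-methoxy-6-[(4-methoxyphenyl)methoxy]phenyl]acetate F3. The enantiomer of the dirhodium tetracarboxylate Rh2(S-PTTL)4 (PTTL = N-phthaloyl-tert-leucinate) that sets (2R) then catalyses insertion of the donor–acceptor carbene into the benzylic C–H bond of the 4-methoxybenzyl ether and closes dihydrobenzofuran 3 as methyl (2R,3S)-6-methoxy-2-(4-methoxyphenyl)-4-(G2)-2,3-dihydro-1-benzofuran-3-carboxylate F4 (cis ester). NaOMe in MeOH equilibrates F4 to the trans ester 32, where the route is rejoined; hydrolysis as in step 17 gives 33.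

Step 9 (and its repeat, step 14).
- What may go wrong: transmetalation of the carbonyl-chelated, ortho-substituted arylzinc may be slow and bond formation at the flanked C3 sluggish. The benzylic radical would then be reduced or dimerise, or the alkylnickel species would lose the C2 hydrogen by β-hydride elimination. Nickel-catalysed 1,4-addition of the arylzinc to chromone units may also consume reagent.
- Fallback: it sets out from 18 and unmetalated 7 and returns at 19. It is a reductive cross-electrophile coupling (NiBr2·glyme, 4,4′-di-tert-butyl-2,2′-bipyridine, Zn powder, DMA, 25 °C), in which the aryl bromide enters by oxidative addition to low-valent nickel and no organozinc is present. It makes no new compound (F0).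

Step 16 (and steps 5 and 11).
- What may go wrong: β-elimination of the ring oxygen from the lithium enolate, or from the enolate of the trifluoroacetyl ketone, followed by reclosure (retro-oxa-Michael and oxa-Michael), would erode the C2 configuration.
- Fallback: it sets out from 28 and avoids enolates altogether. Heating with 5 (toluene, 90 °C) gives (2S)-3-[(E)-(dimethylamino)methylidene]-7-methoxy-2-(4-methoxyphenyl)-5-(G2)-2,3-dihydro-4H-chromen-4-one F5 (C2 arranged as in 28). Diazo transfer to this enaminone with 4-toluenesulfonyl azide (CH2Cl2, 20 °C) then gives 30, where the route is rejoined.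

Step 20.
- What may go wrong: Lewis-acid ionisation of the C2–O bonds to 4-oxyphenyl-stabilised benzylic cations would cause ring opening, epimerisation or Friedel–Crafts capture by neighbouring rings. Hydrogen bromide may add to or cyclise the stilbene, and cleavage of all nine ethers may be incomplete.
- Fallback: it sets out from 35 and returns at 36. The mechanism changes from electrophilic to nucleophilic ether cleavage: EtSNa in DMF at 130 °C attacks the methyl groups in an SN2 reaction, so no acid and no cation are involved. It makes no new compound (F0).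

## Further compounds

F1 | step 17 | methyl 2-[2-iodo-4-methoxy-6-[(4-methoxyphenyl)methoxy]phenyl]acetate | COC(=O)Cc1c(I)cc(OC)cc1OCc1ccc(OC)cc1
F2 | step 17 | methyl 2-[2-(G2)-4-methoxy-6-[(4-methoxyphenyl)methoxy]phenyl]acetate | COc1ccc(/C=C/c2cc(OC)cc3c2[C@@H](c2cc(OC)cc4c2[C@H](c2cc(OC)cc(OCc5ccc(OC)cc5)c2CC(=O)OC)[C@@H](c2ccc(OC)cc2)O4)[C@H](c2ccc(OC)cc2)O3)cc1
F3 | step 17 | methyl 2-diazo-2-[2-(G2)-4-methoxy-6-[(4-methoxyphenyl)methoxy]phenyl]acetate | COc1ccc(/C=C/c2cc(OC)cc3c2[C@@H](c2cc(OC)cc4c2[C@H](c2cc(OC)cc(OCc5ccc(OC)cc5)c2C(=[N+]=[N-])C(=O)OC)[C@@H](c2ccc(OC)cc2)O4)[C@H](c2ccc(OC)cc2)O3)cc1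
F4 | step 17 | methyl (2R,3S)-6-methoxy-2-(4-methoxyphenyl)-4-(G2)-2,3-dihydro-1-benzofuran-3-carboxylate (cis ester) | COc1ccc(/C=C/c2cc(OC)cc3c2[C@@H](c2cc(OC)cc4c2[C@H](c2cc(OC)cc5c2[C@H](C(=O)OC)[C@H](c2ccc(OC)cc2)O5)[C@@H](c2ccc(OC)cc2)O4)[C@H](c2ccc(OC)cc2)O3)cc1
F0 | step 9 | none | none
F5 | step 16 | (2S)-3-[(E)-(dimethylamino)methylidene]-7-methoxy-2-(4-methoxyphenyl)-5-(G2)-2,3-dihydro-4H-chromen-4-one | COc1ccc(/C=C/c2cc(OC)cc3c2[C@@H](c2cc(OC)cc4c2[C@H](c2cc(OC)cc5c2C(=O)/C(=C/N(C)C)[C@H](c2ccc(OC)cc2)O5)[C@@H](c2ccc(OC)cc2)O4)[C@H](c2ccc(OC)cc2)O3)cc1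
F0 | step 20 | none | none
A1 | alternative 1 | permethylated tris(dihydrobenzofuran) with bromine at C4 of ring A1 in place of the styryl group | Brc1cc(OC)cc2c1[C@@H](c1cc(OC)cc3c1[C@H](c1cc(OC)cc4c1[C@@H](c1cc(OC)cc(OC)c1)[C@H](c1ccc(OC)cc1)O4)[C@@H](c1ccc(OC)cc1)O3)[C@H](c1ccc(OC)cc1)O2
A2 | alternative 2 | 2,4-dihydroxybenzophenone whose new ring A2 links C3 of dihydrobenzofuran 1 to the carbonyl group on ring A3 | COc1ccc(/C=C/c2cc(OC)cc3c2[C@@H](c2cc(O)cc(O)c2C(=O)c2cc(OC)cc5c2[C@@H](c2cc(OC)cc(OC)c2)[C@H](c2ccc(OC)cc2)O5)[C@H](c2ccc(OC)cc2)O3)cc1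
A3 | alternative 3 | nona-O-methylmiyabenol A (identical with 35) | COc1ccc(/C=C/c2cc(OC)cc3c2[C@@H](c2cc(OC)cc4c2[C@H](c2cc(OC)cc5c2[C@@H](c2cc(OC)cc(OC)c2)[C@H](c2ccc(OC)cc2)O5)[C@@H](c2ccc(OC)cc2)O4)[C@H](c2ccc(OC)cc2)O3)cc1
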